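## The problem

The target 28 is a fourteen-membered carbocycle. Its ring atoms are numbered here C1 to C14 from the ester-bearing alkene carbon: C1=C2, acetoxy at C3, methyl at C5, diene C5=C6–C7=C8, isopropyl at C8, hydroxyl at C10, second ester at C11, C11=C12, then C13 and C14 back to C1. There are only two stereocentres, C3 (R, acetate) and C10 (R, carbinol). They lie on opposite sides of the ring, too far apart for either to direct the other, so each must be set independently. Most of the stereochemical load is in four trisubstituted alkenes: both enoates have the ester cis to the ring chain (C3 at C1=C2, C13 at C11=C12), C5=C6 is E, and C7=C8 has the ring carbons C6 and C9 cis, which Claisen-type and thermodynamic methods do not deliver. Two lactonisations constrain the order of events: a free C3 hydroxyl would close onto the cis ester at C1 (butenolide) and a free C14 hydroxyl onto the cis ester at C11 (six-membered lactone). The C3 acetate must therefore be in place before C1=C2 is made, and once that alkene exists the acetate is allylic and must not meet zerovalent palladium or alkoxide. The diene and the doubly allylic C9 methylene exclude strong acid and oxidants late in the route. The feature that opens the molecule is the C7 to C10 segment: the C10 carbinol is homoallylic to C7=C8, C8 carries the isopropyl branch and C7 sits between two alkenes, which is the pattern left by an alpha-alkenyl 2-isopropylallyl boronate adding to an aldehyde through its CH2 terminus.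

## Retrosynthesis

28 from 27. No skeletal bond is cut; the last step only frees the C10 hydroxyl from its tert-butyldimethylsilyl ether. A silyl ether is chosen for C10 because it survives all later operations and is removed by HF·pyridine, which leaves the allylic acetate and the esters alone.

27 from 26. The ring is opened at C1=C2. This is the one ring alkene whose halves are a stabilised carbanion (C1, flanked by the ester) and an aldehyde (C2). Opening C11=C12 in the same way would place the phosphonate beta to the C10 oxygen, where it eliminates, and opening the diene would undo the fragment union. Precursor 26 is an open chain with the C2 aldehyde, the C3 acetate and a bis(trifluoroethyl) phosphonoacetate at C1. The forward reaction must give the Z enoate during ring closure and be mild enough for an alpha-acetoxy aldehyde.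

26 from 25, 23 and 22. No skeletal bond is cut. The aldehyde and the acetate are traced to the C2,C3 isopropylidene acetal of 22. Hydrolysis gives diol 23. The primary hydroxyl is capped as its triethylsilyl ether (24) and the secondary one acetylated (25) in one flask, and the primary silyl ether is oxidised directly to aldehyde 26. This is shorter than carrying two different oxygen protecting groups from the start, and the hydroxy acetate, which can shift its acetyl group, is never handled.

22 from 21, 20, 19, 18 and 17. The C1–C14 bond is cut to the commercial Still–Gennari phosphonoacetate and primary halide 21. The C11 ester carbon is removed to CO, methanol and vinyl iodide 20. The order is forced. Carbonylation needs zerovalent palladium, methanol and base, which a trifluoroethyl phosphonate and an allylic acetate would not survive, so it precedes both. C14 is carried through it as a chloride (from alcohol 19, itself from bis-silyl ether 18 and alcohol 17), because a C14 alcohol would lactonise onto the new cis ester and an alkyl iodide would not survive the palladium step.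

17 from 6, 9 and 12. The bonds C6–C7 and C9–C10 are cut in one operation. The alternatives considered were:
- a Suzuki cut at C6–C7, which would need a C7 alkenyl halide with C6 cis to C9, a geometry not available by simple carbometalation;
- a Claisen cut, which gives the wrong C7=C8 isomer.

The chosen cut lets the C8 isopropyl group enforce the alkene geometry through allylic strain and relays one boron-bearing stereocentre (C7) to C10. The precursors are three small pieces: alkenyl boronate 6 (C2–C6, with C3 from the chiral pool), achiral allyl carbamate 9 (C7–C9 and the isopropyl group) and iodoenal 12 (C10–C14). The forward reaction passes through lithiated carbamate 13, boronate complex 14, allylboronate 15 and borate 16. It must control the configuration at C7, the site of borylation and the terminus of 15 that attacks the aldehyde.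

6 from 5, 3, 2 and 1. The C6–B bond is traced to iodide 5. The C5 methyl and the C6 iodine come from syn carboalumination of alkyne 3 (via alkenylalane 4) followed by iodinolysis, which fixes C5=C6 as E. Alkyne 3 comes from aldehyde 2 by one-carbon homologation, and 2 from commercial alcohol 1, the acetonide of (R)-butane-1,2,4-triol derived from D-malic acid, which supplies C3.

9 from 8 and 7; 12 from 11 and 10. Carbamate 9 is the carbamoyl derivative of 2-isopropylallyl alcohol 8, made in one step by adding an isopropyl Grignard reagent to propargyl alcohol 7. Iodoenal 12 comes from enal 11 by alpha-iodination, and 11 from commercial silyl ether 10 by cross-metathesis with but-2-enal.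

## Roads not taken

Alternative 1: Ring closure at C4–C5 by nickel-catalysed electroreductive decarboxylative coupling.
- Cut and key step: open-chain precursor A2 carries an N-acyloxyphthalimide at the future C4 and a dienyl iodide at C5. Cathodic reduction with NiCl2(dme) and 2,2'-bipyridine would release CO2, generate the primary C4 radical and couple it with the C5 iodide to give macrocycle A1, the C10 triethylsilyl ether of 28.
- Merits: both enoate geometries are fixed in an open chain, where intermolecular Z-selective olefination is most reliable, and ring closure needs no base. On the C1=C2 question this road is better than the chosen one, which must obtain Z selectivity during ring closure.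
- Weak points: the C4 radical is beta to the C3 acetoxy group, and once it is bound to nickel, loss of acetate to a C3=C4 alkene is an obvious escape. Two enoates in the chain are radical acceptors. A catalytic cross-electrophile coupling has to turn over at macrocyclisation dilution. Above all, A2 already contains the C7=C8 alkene, so the hardest geometry is left to some other step.
- Comparison: the chosen plan sets against the olefination risk a ring closure of a documented class and a union step that creates C10 and C7=C8 together.

Alternative 2: Ring closure at C7–C8 by acylium–olefin cyclisation.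
- Cut and key step: open-chain acid chloride A4 would be ionised by SnCl4. The terminal isopropylidene attacks the C7 acylium ion and chloride captures the tertiary cation, giving ketone A3 with a 2-chloropropan-2-yl group at C8.
- Merits: cheap reagents, no organometallic partner, a trivially accessible alkene terminus, and enoate geometries again set before ring closure.
- Weak points: the acylium ion is conjugated and weakly electrophilic, and SnCl4 must discriminate among five Lewis-basic oxygen functions. A3 is also far from the target: C7 is a ketone and C8 is sp3. Reduction, dehydration across C7–C8 and removal of chlorine would be needed. The dehydration has no control over the C7=C8 geometry and can also run toward the isopropyl carbon, and the C8 stereocentre is made only to be destroyed.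
- Comparison: it may reach a ring in fewer steps, but it leaves the defining alkene unsolved. The chosen plan settles that alkene in the step that joins the fragments.

Alternative 3: Ring expansion of a cyclobutene.
- Cut and key step: heating cis-fused bicyclo[10.2.0] cyclobutene A6 would break the C5–C8 bond by conrotatory 4π opening and give A5, the C10 silyl ether of 28, which is identical with 27.
- Merits: no reagent, neutral conditions, every functional group tolerated. As a single step it is cleaner than any step of the chosen plan.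
- Weak points: two conrotatory senses exist and only the one turning C4 outward and C9 inward gives the required diene. With methyl versus ring methylene at C5 and isopropyl versus ring methylene at C8, nothing in A6 makes that choice reliably. A6 has two adjacent quaternary stereocentres in a strained ring fused to a twelve-membered ring that still needs its own macrocyclisation.
- Comparison: the difficulty is moved into the synthesis of A6. The chosen plan uses the chiral pool and acyclic stereocontrol with far simpler intermediates.

Key step: step 9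

Assumption: the lithiation of 9 is taken to follow the sense known for alkyl carbamates ((−)-sparteine gives the (S)-lithio compound) with boron capture under retention, so (+)-sparteine is specified; if the sense is reversed for this allylic case, (−)-sparteine takes its place and nothing else changes.

Step 1
Reactants: 1 (R)-2-(2,2-dimethyl-1,3-dioxolan-4-yl)ethan-1-ol
Product: 2 (R)-2-(2,2-dimethyl-1,3-dioxolan-4-yl)acetaldehyde
Conditions: TEMPO (0.1 equiv), PhI(OAc)2 (1.1 equiv), CH2Cl2, rt
Reagents that add atoms: none
Why: Oxoammonium (TEMPO) oxidation of a primary alcohol stops at the aldehyde without base, so the acetal is kept and the beta-alkoxy aldehyde does not eliminate; the C3 centre is not alpha to the carbonyl and cannot epimerise.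

Step 2
Reactants: 2 (R)-2-(2,2-dimethyl-1,3-dioxolan-4-yl)acetaldehyde
Product: 3 (R)-2,2-dimethyl-4-(prop-2-yn-1-yl)-1,3-dioxolane
Conditions: dimethyl (1-diazo-2-oxopropyl)phosphonate (1.3 equiv), K2CO3, MeOH, 0 °C to rt
Reagents that add atoms: dimethyl (1-diazo-2-oxopropyl)phosphonate, COP(=O)(OC)C(=[N+]=[N-])C(C)=O
Why: Ohira–Bestmann variant of the Seyferth–Gilbert homologation: methanolysis frees the diazomethylphosphonate anion, which adds to the aldehyde; loss of phosphate and N2 with 1,2-shift gives the terminal alkyne C5≡C6.

Step 3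
Reactants: 3 (R)-2,2-dimethyl-4-(prop-2-yn-1-yl)-1,3-dioxolane
Product: 5 (R,E)-4-(3-iodo-2-methylprop-2-en-1-yl)-2,2-dimethyl-1,3-dioxolane, via alkenylalane 4 (not isolated)
Conditions: AlMe3 (2.5 equiv), Cp2ZrCl2 (0.25 equiv), CH2Cl2, 0 °C to rt; then I2, THF, −30 to 0 °C
Reagents that add atoms: trimethylaluminium, C[Al](C)C; iodine, II
Why: Negishi zirconium-catalysed carboalumination adds methyl and aluminium syn across the terminal alkyne with methyl on the internal carbon, and iodinolysis of the C–Al bond goes with retention, which fixes C5=C6 as E.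

Step 4
Reactants: 5 (R,E)-4-(3-iodo-2-methylprop-2-en-1-yl)-2,2-dimethyl-1,3-dioxolane
Product: 6 2-[(E)-3-[(4R)-2,2-dimethyl-1,3-dioxolan-4-yl]-2-methylprop-1-en-1-yl]-4,4,5,5-tetramethyl-1,3,2-dioxaborolane
Conditions: B2pin2 (1.1 equiv), PdCl2(PPh3)2 (3 mol%), PPh3 (6 mol%), KOPh (1.5 equiv), toluene, 50 °C
Reagents that add atoms: bis(pinacolato)diboron, CC1(C)OB(OC1(C)C)B1OC(C)(C)C(C)(C)O1
Why: Miyaura borylation of an alkenyl iodide; oxidative addition, boron transfer from the phenoxide-activated diboron and reductive elimination keep the alkene geometry, and the weak phenoxide base holds back Suzuki homocoupling.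

Step 5
Reactants: 7 prop-2-yn-1-ol
Product: 8 3-methyl-2-methylidenebutan-1-ol
Conditions: i-PrMgCl (2.5 equiv), CuI (10 mol%), Et2O, −10 °C to reflux; aq. NH4Cl
Reagents that add atoms: isopropylmagnesium chloride, CC(C)[Mg]Cl
Why: Copper-catalysed carbomagnesiation of propargyl alcohol: the magnesium alkoxide directs the isopropyl group to the internal alkyne carbon through a five-membered chelate, and protonolysis of the vinyl–magnesium bond leaves the 2-substituted allyl alcohol.

Step 6
Reactants: 8 3-methyl-2-methylidenebutan-1-ol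
Product: 9 3-methyl-2-methylidenebutyl N,N-di(propan-2-yl)carbamate
Conditions: NaH, THF, 0 °C; then i-Pr2NC(O)Cl, rt to reflux
Reagents that add atoms: N,N-diisopropylcarbamoyl chloride, CC(C)N(C(C)C)C(=O)Cl
Why: O-Acylation of the sodium alkoxide by the hindered carbamoyl chloride gives the base-stable carbamate that directs alpha-lithiation and later acts as leaving group.

Step 7
Reactants: 10 tert-butyl(but-3-en-1-yloxy)dimethylsilane
Product: 11 (E)-5-[(tert-butyldimethylsilyl)oxy]pent-2-enal
Conditions: (E)-but-2-enal (5 equiv), second-generation Grubbs catalyst (3 mol%), CH2Cl2, 40 °C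
Reagents that add atoms: (E)-but-2-enal, C/C=C/C=O
Why: Olefin cross-metathesis of a terminal alkene with an excess of an electron-poor enal that does not readily homodimerise; propene escapes and the conjugated product forms as the E isomer under thermodynamic control.

Step 8
Reactants: 11 (E)-5-[(tert-butyldimethylsilyl)oxy]pent-2-enal
Product: 12 (Z)-5-[(tert-butyldimethylsilyl)oxy]-2-iodopent-2-enal
Conditions: I2 (1.5 equiv), K2CO3, DMAP (0.2 equiv), THF/H2O (1:1), rt
Reagents that add atoms: iodine, II
Why: Amine-catalysed alpha-iodination of an enal (conjugate addition of DMAP, iodination of the enolate, loss of DMAP); the addition–elimination path returns the more stable isomer with the formyl group trans to the chain, which carries the Z descriptor once iodine is on C11.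

Step 9
Reactants: 9 3-methyl-2-methylidenebutyl N,N-di(propan-2-yl)carbamate; 6 2-[(E)-3-[(4R)-2,2-dimethyl-1,3-dioxolan-4-yl]-2-methylprop-1-en-1-yl]-4,4,5,5-tetramethyl-1,3,2-dioxaborolane; 12 (Z)-5-[(tert-butyldimethylsilyl)oxy]-2-iodopent-2-enal
Product: 17 (3Z,5R,7E,9E)-1-[(tert-butyldimethylsilyl)oxy]-11-[(4R)-2,2-dimethyl-1,3-dioxolan-4-yl]-4-iodo-10-methyl-7-(propan-2-yl)undeca-3,7,9-trien-5-ol, via lithiated carbamate 13 (not isolated), via boronate complex 14 (not isolated), via allylboronate 15 (not isolated), via borate ester 16 (not isolated)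
Conditions: 9 (1.4 equiv), (+)-sparteine (1.4 equiv), s-BuLi (1.3 equiv), Et2O, −78 °C; 6 (1.0 equiv), −78 °C; −78 to 35 °C; 12 (1.5 equiv), 0 °C to rt; pH 7 buffer
Reagents that add atoms: none
Why: Proposed new method: the closest known reaction type is the lithiation–borylation–allylboration sequence, in which a sparteine-complexed alpha-lithiated alkyl carbamate is captured by an alkenyl pinacol boronate and the rearranged allylboronate adds in situ to an aldehyde; alpha-lithiated 2-alkenyl carbamates are likewise known to give alpha-carbamoyloxy allylboron compounds that undergo 1,2-shift, but an allylic carbamate has not been paired with an alkenyl boronate, and the doubly allylic boronate that results is new. Mechanistically, s-BuLi/(+)-sparteine removes one enantiotopic C7 hydrogen of 9 to give 13, the carbamate carbonyl guides the boron of 6 to C7 with retention to give 14, and on warming the C6 alkenyl group migrates from boron to C7 anti to the leaving carbamate to give 15. Boronate 15 then adds to aldehyde 12 through its CH2 terminus C9 in a closed six-membered chair, and aqueous work-up of borate 16 frees 17. No ring is formed. The only new stereocentre, C10, is controlled by 1,3-transfer from C7: the C6 group takes the axial site to escape A1,2 strain with the C8 isopropyl group and the aldehyde residue sits equatorial, so (R)-C7 gives (R)-C10 and, in the same event, the C7=C8 alkene with C6 cis to C9. The step needs enantiocontrol at C7 (set by the diamine and preserved by boron capture at −78 °C), alpha- instead of gamma-borylation (oxygen-directed delivery), and attack of the aldehyde at C9 and not at C5 (C5 is fully substituted and would have to become a quaternary centre); the C5=C6 geometry of 6 and the Z geometry of 12 are not touched.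

Step 10
Reactants: 17 (3Z,5R,7E,9E)-1-[(tert-butyldimethylsilyl)oxy]-11-[(4R)-2,2-dimethyl-1,3-dioxolan-4-yl]-4-iodo-10-methyl-7-(propan-2-yl)undeca-3,7,9-trien-5-ol
Product: 18 C10 tert-butyldimethylsilyl ether of 17 (C10 and C14 both silylated)
Conditions: TBSOTf, 2,6-lutidine, CH2Cl2, −78 °C
Reagents that add atoms: tert-butyldimethylsilyl trifluoromethanesulfonate, CC(C)(C)[Si](C)(C)OS(=O)(=O)C(F)(F)F
Why: Silyl triflate with a hindered pyridine base silylates the secondary allylic alcohol at low temperature without touching the acetonide or the vinyl iodide; no stereocentre is involved.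

Step 11
Reactants: 18 C10 tert-butyldimethylsilyl ether of 17
Product: 19 (3Z,5R,7E,9E)-5-[(tert-butyldimethylsilyl)oxy]-11-[(4R)-2,2-dimethyl-1,3-dioxolan-4-yl]-4-iodo-10-methyl-7-(propan-2-yl)undeca-3,7,9-trien-1-ol
Conditions: HF·pyridine, pyridine, THF, 0 °C
Reagents that add atoms: none
Why: Buffered HF·pyridine cleaves the unhindered primary silyl ether much faster than the secondary one next to the iodoalkene, and the acetonide is stable; the C14 alcohol is released while C11 is still an iodide, so no lactone can form.

Step 12
Reactants: 19 (3Z,5R,7E,9E)-5-[(tert-butyldimethylsilyl)oxy]-11-[(4R)-2,2-dimethyl-1,3-dioxolan-4-yl]-4-iodo-10-methyl-7-(propan-2-yl)undeca-3,7,9-trien-1-ol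
Product: 20 C14 chloride corresponding to 19 (C14–OH replaced by C14–Cl)
Conditions: PPh3, N-chlorosuccinimide (premixed), CH2Cl2, 0 °C to rt
Reagents that add atoms: N-chlorosuccinimide, O=C1CCC(=O)N1Cl
Why: Appel-type chlorination: the preformed chlorophosphonium salt activates the primary alcohol and chloride displaces phosphine oxide by SN2 under neutral conditions, so the diene never meets free N-chlorosuccinimide; the alkyl chloride is inert to the palladium step that follows.

Step 13
Reactants: 20 C14 chloride corresponding to 19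
Product: 21 methyl (2Z)-2-[(1R,3E,5E)-1-[(tert-butyldimethylsilyl)oxy]-7-[(4R)-2,2-dimethyl-1,3-dioxolan-4-yl]-6-methyl-3-(propan-2-yl)hepta-3,5-dien-1-yl]-5-chloropent-2-enoate
Conditions: Pd(PPh3)4 (10 mol%), CO (1 atm), MeOH, Et3N, DMF, 55 °C
Reagents that add atoms: carbon monoxide, [C-]#[O+]; methanol, CO
Why: Palladium-catalysed methoxycarbonylation: zerovalent palladium inserts into the vinyl C–I bond, CO inserts and methanol cleaves the acyl complex with retention of alkene geometry, so the ester ends cis to C13; the alkyl chloride does not react with this catalyst.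

Step 14
Reactants: 21 methyl (2Z)-2-[(1R,3E,5E)-1-[(tert-butyldimethylsilyl)oxy]-7-[(4R)-2,2-dimethyl-1,3-dioxolan-4-yl]-6-methyl-3-(propan-2-yl)hepta-3,5-dien-1-yl]-5-chloropent-2-enoate
Product: 22 C1 bis(2,2,2-trifluoroethyl) phosphonoacetate: 21 with C14–Cl replaced by C14–CH(CO2Me)P(O)(OCH2CF3)2 (both C1 epimers)
Conditions: methyl 2-[bis(2,2,2-trifluoroethoxy)phosphoryl]acetate (3 equiv), NaH (2.8 equiv), DMF, 0 °C; then 21, NaI (0.5 equiv), 45 °C
Reagents that add atoms: methyl 2-[bis(2,2,2-trifluoroethoxy)phosphoryl]acetate, COC(=O)CP(=O)(OCC(F)(F)F)OCC(F)(F)F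
Why: SN2 alkylation of the sodium salt of the Still–Gennari phosphonoacetate, used in excess to suppress double alkylation, by the primary halide after chloride–iodide exchange in the flask (Finkelstein); the soft, weakly basic carbanion favours substitution over elimination, and the C1 epimer mixture is of no consequence.

Step 15
Reactants: 22 C1 bis(2,2,2-trifluoroethyl) phosphonoacetate with C2,C3 acetonide
Product: 23 C2,C3 diol corresponding to 22
Conditions: AcOH/H2O (4:1), 35 °C
Reagents that add atoms: none
Why: Acid-catalysed hydrolysis of the terminal isopropylidene acetal; the hindered secondary silyl ether, the esters and the phosphonate tolerate aqueous acetic acid at this temperature.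

Step 16
Reactants: 23 C2,C3 diol corresponding to 22
Product: 25 C3 acetate C2 triethylsilyl ether of 23, via monosilyl ether 24 (not isolated)
Conditions: TESCl (1.05 equiv), imidazole, CH2Cl2, −40 °C; then Ac2O, pyridine, DMAP (0.1 equiv), 0 °C
Reagents that add atoms: chlorotriethylsilane, CC[Si](CC)(CC)Cl; acetic anhydride, CC(=O)OC(C)=O
Why: The primary hydroxyl is silylated selectively at low temperature on steric grounds and the remaining secondary hydroxyl is acetylated by DMAP-catalysed acyl transfer in the same flask; capping the primary oxygen first rules out acetyl migration, and C3 keeps its configuration because its C–O bond is not touched.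

Step 17
Reactants: 25 C3 acetate C2 triethylsilyl ether of 23
Product: 26 C2 aldehyde: 25 with C2–OSiEt3 converted into C2=O
Conditions: (COCl)2, DMSO, CH2Cl2, −78 to −40 °C; Et3N, −78 to −20 °C
Reagents that add atoms: none
Why: Swern oxidation applied to a primary triethylsilyl ether: the chlorosulfonium salt cleaves the Si–O bond and the alkoxysulfonium ylide collapses to the aldehyde while the tert-butyldimethylsilyl ether stays; the free hydroxy acetate is never formed, and the low temperature limits epimerisation of the alpha-acetoxy aldehyde.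

Step 18
Reactants: 26 C2 aldehyde with C3 acetate and C1 phosphonoacetate
Product: 27 dimethyl (1Z,3R,5E,7E,10R,11Z)-3-(acetyloxy)-10-[(tert-butyldimethylsilyl)oxy]-5-methyl-8-(propan-2-yl)cyclotetradeca-1,5,7,11-tetraene-1,11-dicarboxylate
Conditions: K2CO3 (6 equiv), 18-crown-6 (12 equiv), toluene (0.001 M), −20 °C to rt
Reagents that add atoms: none
Why: Intramolecular Still–Gennari modification of the Horner–Wadsworth–Emmons reaction at high dilution closes the 14-membered ring by attack of the C1 phosphonate carbanion on the C2 aldehyde; fast, irreversible collapse of the kinetic adduct of the trifluoroethyl phosphonate gives the enoate with the ester cis to C3 (Z). The carbonate/crown ether base deprotonates only the phosphonoacetate, which spares the acetate, the second ester and the C3 centre.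

Step 19
Reactants: 27 dimethyl (1Z,3R,5E,7E,10R,11Z)-3-(acetyloxy)-10-[(tert-butyldimethylsilyl)oxy]-5-methyl-8-(propan-2-yl)cyclotetradeca-1,5,7,11-tetraene-1,11-dicarboxylate
Product: 28 dimethyl (1Z,3R,5E,7E,10R,11Z)-3-(acetyloxy)-10-hydroxy-5-methyl-8-(propan-2-yl)cyclotetradeca-1,5,7,11-tetraene-1,11-dicarboxylate
Conditions: HF·pyridine, pyridine, THF, 0 °C to rt
Reagents that add atoms: none
Why: Cleavage of the secondary silyl ether by fluoride under mildly acidic conditions; HF·pyridine neither cleaves nor shifts the allylic acetate and leaves the methyl esters alone, whereas a basic fluoride source could free the C3 hydroxyl and lead to the butenolide.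

Compound list

1 | (R)-2-(2,2-dimethyl-1,3-dioxolan-4-yl)ethan-1-ol | CC1(C)OC[C@H](O1)CCO | starting material
2 | (R)-2-(2,2-dimethyl-1,3-dioxolan-4-yl)acetaldehyde | CC1(C)OC[C@H](O1)CC=O | intermediate
3 | (R)-2,2-dimethyl-4-(prop-2-yn-1-yl)-1,3-dioxolane | CC1(C)OC[C@H](O1)CC#C | intermediate
4 | [(E)-3-[(4R)-2,2-dimethyl-1,3-dioxolan-4-yl]-2-methylprop-1-en-1-yl]dimethylalane | CC1(C)OC[C@H](O1)C/C(C)=C/[Al](C)C | intermediate (not isolated)
5 | (R,E)-4-(3-iodo-2-methylprop-2-en-1-yl)-2,2-dimethyl-1,3-dioxolane | CC1(C)OC[C@H](O1)C/C(C)=C/I | intermediate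
6 | 2-[(E)-3-[(4R)-2,2-dimethyl-1,3-dioxolan-4-yl]-2-methylprop-1-en-1-yl]-4,4,5,5-tetramethyl-1,3,2-dioxaborolane | CC1(C)OC[C@H](O1)C/C(C)=C/B2OC(C)(C)C(C)(C)O2 | intermediate
7 | prop-2-yn-1-ol | C#CCO | starting material
8 | 3-methyl-2-methylidenebutan-1-ol | C=C(C(C)C)CO | intermediate
9 | 3-methyl-2-methylidenebutyl N,N-di(propan-2-yl)carbamate | C=C(C(C)C)COC(=O)N(C(C)C)C(C)C | intermediate
10 | tert-butyl(but-3-en-1-yloxy)dimethylsilane | C=CCCO[Si](C)(C)C(C)(C)C | starting material
11 | (E)-5-[(tert-butyldimethylsilyl)oxy]pent-2-enal | O=C/C=C/CCO[Si](C)(C)C(C)(C)C | intermediate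
12 | (Z)-5-[(tert-butyldimethylsilyl)oxy]-2-iodopent-2-enal | O=C/C(I)=C/CCO[Si](C)(C)C(C)(C)C | intermediate
13 | (R)-1-lithio-3-methyl-2-methylidenebutyl N,N-di(propan-2-yl)carbamate, as its (+)-sparteine complex | [Li][C@@H](OC(=O)N(C(C)C)C(C)C)C(=C)C(C)C | intermediate (not isolated)
14 | lithium boronate complex of 6 with 13 (boron bonded to C6 and to (R)-C7 bearing the carbamate) | [Li+].CC1(C)OC[C@H](O1)C/C(C)=C/[B-]2(OC(C)(C)C(C)(C)O2)[C@@H](OC(=O)N(C(C)C)C(C)C)C(=C)C(C)C | intermediate (not isolated)
15 | 2-[(3R,4E)-6-[(4R)-2,2-dimethyl-1,3-dioxolan-4-yl]-5-methyl-2-(propan-2-yl)hexa-1,4-dien-3-yl]-4,4,5,5-tetramethyl-1,3,2-dioxaborolane | CC1(C)OC[C@H](O1)C/C(C)=C/[C@@H](B2OC(C)(C)C(C)(C)O2)C(=C)C(C)C | intermediate (not isolated)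
16 | pinacol borate ester of 17 (C10–O–B) | CC1(C)OC[C@H](O1)C/C(C)=C/C=C(/C(C)C)C[C@@H](OB2OC(C)(C)C(C)(C)O2)/C(I)=C/CCO[Si](C)(C)C(C)(C)C | intermediate (not isolated)
17 | (3Z,5R,7E,9E)-1-[(tert-butyldimethylsilyl)oxy]-11-[(4R)-2,2-dimethyl-1,3-dioxolan-4-yl]-4-iodo-10-methyl-7-(propan-2-yl)undeca-3,7,9-trien-5-ol | CC1(C)OC[C@H](O1)C/C(C)=C/C=C(/C(C)C)C[C@@H](O)/C(I)=C/CCO[Si](C)(C)C(C)(C)C | intermediate
18 | (3Z,5R,7E,9E)-1,5-bis[(tert-butyldimethylsilyl)oxy]-11-[(4R)-2,2-dimethyl-1,3-dioxolan-4-yl]-4-iodo-10-methyl-7-(propan-2-yl)undeca-3,7,9-triene | CC1(C)OC[C@H](O1)C/C(C)=C/C=C(/C(C)C)C[C@@H](O[Si](C)(C)C(C)(C)C)/C(I)=C/CCO[Si](C)(C)C(C)(C)C | intermediate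
19 | (3Z,5R,7E,9E)-5-[(tert-butyldimethylsilyl)oxy]-11-[(4R)-2,2-dimethyl-1,3-dioxolan-4-yl]-4-iodo-10-methyl-7-(propan-2-yl)undeca-3,7,9-trien-1-ol | CC1(C)OC[C@H](O1)C/C(C)=C/C=C(/C(C)C)C[C@@H](O[Si](C)(C)C(C)(C)C)/C(I)=C/CCO | intermediate
20 | tert-butyl{[(3Z,5R,7E,9E)-1-chloro-11-[(4R)-2,2-dimethyl-1,3-dioxolan-4-yl]-4-iodo-10-methyl-7-(propan-2-yl)undeca-3,7,9-trien-5-yl]oxy}dimethylsilane | CC1(C)OC[C@H](O1)C/C(C)=C/C=C(/C(C)C)C[C@@H](O[Si](C)(C)C(C)(C)C)/C(I)=C/CCCl | intermediate
21 | methyl (2Z)-2-[(1R,3E,5E)-1-[(tert-butyldimethylsilyl)oxy]-7-[(4R)-2,2-dimethyl-1,3-dioxolan-4-yl]-6-methyl-3-(propan-2-yl)hepta-3,5-dien-1-yl]-5-chloropent-2-enoate | CC1(C)OC[C@H](O1)C/C(C)=C/C=C(/C(C)C)C[C@@H](O[Si](C)(C)C(C)(C)C)/C(C(=O)OC)=C/CCCl | intermediate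
22 | dimethyl (5Z)-2-[bis(2,2,2-trifluoroethoxy)phosphoryl]-6-[(1R,3E,5E)-1-[(tert-butyldimethylsilyl)oxy]-7-[(4R)-2,2-dimethyl-1,3-dioxolan-4-yl]-6-methyl-3-(propan-2-yl)hepta-3,5-dien-1-yl]hept-5-enedioate (both C2 epimers) | CC1(C)OC[C@H](O1)C/C(C)=C/C=C(/C(C)C)C[C@@H](O[Si](C)(C)C(C)(C)C)/C(C(=O)OC)=C/CCC(C(=O)OC)P(=O)(OCC(F)(F)F)OCC(F)(F)F | intermediate
23 | dimethyl (5Z)-2-[bis(2,2,2-trifluoroethoxy)phosphoryl]-6-[(1R,3E,5E,8R)-1-[(tert-butyldimethylsilyl)oxy]-8,9-dihydroxy-6-methyl-3-(propan-2-yl)nona-3,5-dien-1-yl]hept-5-enedioate | OC[C@H](O)C/C(C)=C/C=C(/C(C)C)C[C@@H](O[Si](C)(C)C(C)(C)C)/C(C(=O)OC)=C/CCC(C(=O)OC)P(=O)(OCC(F)(F)F)OCC(F)(F)F | intermediate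
24 | dimethyl (5Z)-2-[bis(2,2,2-trifluoroethoxy)phosphoryl]-6-[(1R,3E,5E,8R)-1-[(tert-butyldimethylsilyl)oxy]-8-hydroxy-6-methyl-3-(propan-2-yl)-9-[(triethylsilyl)oxy]nona-3,5-dien-1-yl]hept-5-enedioate | CC[Si](CC)(CC)OC[C@H](O)C/C(C)=C/C=C(/C(C)C)C[C@@H](O[Si](C)(C)C(C)(C)C)/C(C(=O)OC)=C/CCC(C(=O)OC)P(=O)(OCC(F)(F)F)OCC(F)(F)F | intermediate (not isolated)
25 | dimethyl (5Z)-6-[(1R,3E,5E,8R)-8-(acetyloxy)-1-[(tert-butyldimethylsilyl)oxy]-6-methyl-3-(propan-2-yl)-9-[(triethylsilyl)oxy]nona-3,5-dien-1-yl]-2-[bis(2,2,2-trifluoroethoxy)phosphoryl]hept-5-enedioate | CC[Si](CC)(CC)OC[C@H](OC(C)=O)C/C(C)=C/C=C(/C(C)C)C[C@@H](O[Si](C)(C)C(C)(C)C)/C(C(=O)OC)=C/CCC(C(=O)OC)P(=O)(OCC(F)(F)F)OCC(F)(F)F | intermediate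
26 | dimethyl (5Z)-6-[(1R,3E,5E,8R)-8-(acetyloxy)-1-[(tert-butyldimethylsilyl)oxy]-6-methyl-9-oxo-3-(propan-2-yl)nona-3,5-dien-1-yl]-2-[bis(2,2,2-trifluoroethoxy)phosphoryl]hept-5-enedioate | O=C[C@H](OC(C)=O)C/C(C)=C/C=C(/C(C)C)C[C@@H](O[Si](C)(C)C(C)(C)C)/C(C(=O)OC)=C/CCC(C(=O)OC)P(=O)(OCC(F)(F)F)OCC(F)(F)F | intermediate
27 | dimethyl (1Z,3R,5E,7E,10R,11Z)-3-(acetyloxy)-10-[(tert-butyldimethylsilyl)oxy]-5-methyl-8-(propan-2-yl)cyclotetradeca-1,5,7,11-tetraene-1,11-dicarboxylate | COC(=O)/C1=C\[C@H](OC(C)=O)C/C(C)=C/C=C(/C(C)C)C[C@@H](O[Si](C)(C)C(C)(C)C)/C(C(=O)OC)=C/CC1 | intermediate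
28 | dimethyl (1Z,3R,5E,7E,10R,11Z)-3-(acetyloxy)-10-hydroxy-5-methyl-8-(propan-2-yl)cyclotetradeca-1,5,7,11-tetraene-1,11-dicarboxylate (CNP0189703.2; locants as used in this text) | COC(=O)/C1=C\[C@H](OC(C)=O)C/C(C)=C/C=C(/C(C)C)C[C@@H](O)/C(C(=O)OC)=C/CC1 | target

Total step count: 19. Longest linear sequence: 15 steps (steps 1 to 4, then 9 to 19). The carbamate branch (steps 5 and 6) and the aldehyde branch (steps 7 and 8) have two steps each.

Steps least certain to work

Step 9 (the step marked as a proposed new method).
- What may go wrong: the sparteine-bound allyllithium may lose its configuration before boron capture, which shows up as a poor ratio at C10. Borylation may occur at the gamma terminus C9. The 1,2-shift may be incomplete, or the doubly allylic boronate may react through its C5 terminus.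
- Fallback (known reactions only): it sets out from iodide 5 and aldehyde 12 and returns to the route at 17.
  - 2-Bromo-3-methylbut-1-ene is converted with magnesium into (3-methylbut-1-en-2-yl)magnesium bromide F1.
  - F1 is added to commercial 2-(dichloromethyl)-4,4,5,5-tetramethyl-1,3,2-dioxaborolane (Matteson-type homologation, ZnCl2) to give racemic 2-(1-chloro-3-methyl-2-methylidenebutyl)-4,4,5,5-tetramethyl-1,3,2-dioxaborolane F2.
  - Iodide 5 is converted with t-BuLi into [(E)-3-[(4R)-2,2-dimethyl-1,3-dioxolan-4-yl]-2-methylprop-1-en-1-yl]lithium F3.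
  - F3 displaces chloride from F2 through the boronate complex to give the C7-epimer mixture of the allylboronate F4.
  - F4 adds to 12 as in step 9. The alkene geometry still follows from the A1,2 strain, and the product is the C10-epimer mixture of the homoallylic alcohol F5.
  - Dess–Martin oxidation gives the alpha-iodo enone F6.
  - Corey–Bakshi–Shibata reduction with (S)-2-methyl-CBS-oxazaborolidine and catecholborane, the iodoalkenyl group acting as the large substituent, gives 17.
- Partial repair: if step 9 itself fails only in the ratio at C10, the last two operations (oxidation to F6, CBS reduction) applied to the mixture restore 17.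

Step 18.
- What may go wrong: oligomerisation may compete with ring closure at the dilution where the weak base still acts. Z selectivity may erode when the forming ring restricts the approach of the carbanion. The alpha-acetoxy aldehyde may epimerise at C3 or lose acetic acid under base.
- Fallback: it changes the phosphonate class and the activation (aryl phosphonate, amine base with a sodium salt, no potassium base), which requires a parallel series from chloride 21 and returns at 27.
  - 21 is alkylated as in step 14 with methyl 2-(diphenoxyphosphoryl)acetate to give the diphenyl phosphonate F7.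
  - Acetal hydrolysis gives the diol F8.
  - Silylation gives the monosilyl ether F9 (not isolated), and acetylation gives the acetate F10.
  - Swern oxidation gives the aldehyde F11.
  - Ring closure under Ando conditions (NaI, DBU, THF, high dilution, 0 °C) gives 27.

Step 14.
- What may go wrong: loss of HX from the homoallylic halide toward the conjugated dienoate (the C13 hydrogens are allylic and vinylogous to the C11 ester), double alkylation, or slow exchange of chloride.
- Fallback: it changes the order of events and the electrophile, sets out from alcohol 19 and returns at 22.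
  - 19 is methoxycarbonylated under the conditions of step 13 to give the hydroxy ester F12, which is kept cold and used at once so that it does not lactonise.
  - Tf2O and 2,6-lutidine at −78 °C convert F12 into the triflate F13.
  - The potassium salt of the Still–Gennari phosphonoacetate (from KN(SiMe3)2) alkylates F13 at −78 °C, where substitution outruns elimination, to give 22.

Step 17.
- What may go wrong: incomplete cleavage of the Si–O bond under Swern conditions, or epimerisation and elimination at the alpha-acetoxy aldehyde during the amine stage.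
- Fallback: it replaces the direct oxidative cleavage by deprotection and a neutral oxidation, sets out from 25 and returns at 26.
  - Pyridinium p-toluenesulfonate in MeOH/CH2Cl2 at 0 °C removes the triethylsilyl group under acidic conditions, which do not promote acetyl migration, to give the hydroxy acetate F14.
  - Dess–Martin periodinane buffered with NaHCO3 gives 26.

Further compounds

F1 | step 9 | (3-methylbut-1-en-2-yl)magnesium bromide | CC(C)C(=C)[Mg]Br
F2 | step 9 | 2-(1-chloro-3-methyl-2-methylidenebutyl)-4,4,5,5-tetramethyl-1,3,2-dioxaborolane (racemic) | C=C(C(C)C)C(Cl)B1OC(C)(C)C(C)(C)O1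
F3 | step 9 | [(E)-3-[(4R)-2,2-dimethyl-1,3-dioxolan-4-yl]-2-methylprop-1-en-1-yl]lithium | CC1(C)OC[C@H](O1)C/C(C)=C/[Li]
F4 | step 9 | 2-[(4E)-6-[(4R)-2,2-dimethyl-1,3-dioxolan-4-yl]-5-methyl-2-(propan-2-yl)hexa-1,4-dien-3-yl]-4,4,5,5-tetramethyl-1,3,2-dioxaborolane (C7-epimer mixture of 15) | CC1(C)OC[C@H](O1)C/C(C)=C/C(B2OC(C)(C)C(C)(C)O2)C(=C)C(C)C
F5 | step 9 | (3Z,7E,9E)-1-[(tert-butyldimethylsilyl)oxy]-11-[(4R)-2,2-dimethyl-1,3-dioxolan-4-yl]-4-iodo-10-methyl-7-(propan-2-yl)undeca-3,7,9-trien-5-ol (C10-epimer mixture of 17) | CC1(C)OC[C@H](O1)C/C(C)=C/C=C(/C(C)C)CC(O)/C(I)=C/CCO[Si](C)(C)C(C)(C)C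
F6 | step 9 | (3Z,7E,9E)-1-[(tert-butyldimethylsilyl)oxy]-11-[(4R)-2,2-dimethyl-1,3-dioxolan-4-yl]-4-iodo-10-methyl-7-(propan-2-yl)undeca-3,7,9-trien-5-one | CC1(C)OC[C@H](O1)C/C(C)=C/C=C(/C(C)C)CC(=O)/C(I)=C/CCO[Si](C)(C)C(C)(C)C
F7 | step 18 | diphenyl phosphonate analogue of 22 | CC1(C)OC[C@H](O1)C/C(C)=C/C=C(/C(C)C)C[C@@H](O[Si](C)(C)C(C)(C)C)/C(C(=O)OC)=C/CCC(C(=O)OC)P(=O)(Oc1ccccc1)Oc1ccccc1
F8 | step 18 | diphenyl phosphonate analogue of 23 | OC[C@H](O)C/C(C)=C/C=C(/C(C)C)C[C@@H](O[Si](C)(C)C(C)(C)C)/C(C(=O)OC)=C/CCC(C(=O)OC)P(=O)(Oc1ccccc1)Oc1ccccc1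
F9 | step 18 | diphenyl phosphonate analogue of 24 | CC[Si](CC)(CC)OC[C@H](O)C/C(C)=C/C=C(/C(C)C)C[C@@H](O[Si](C)(C)C(C)(C)C)/C(C(=O)OC)=C/CCC(C(=O)OC)P(=O)(Oc1ccccc1)Oc1ccccc1
F10 | step 18 | diphenyl phosphonate analogue of 25 | CC[Si](CC)(CC)OC[C@H](OC(C)=O)C/C(C)=C/C=C(/C(C)C)C[C@@H](O[Si](C)(C)C(C)(C)C)/C(C(=O)OC)=C/CCC(C(=O)OC)P(=O)(Oc1ccccc1)Oc1ccccc1
F11 | step 18 | diphenyl phosphonate analogue of 26 | O=C[C@H](OC(C)=O)C/C(C)=C/C=C(/C(C)C)C[C@@H](O[Si](C)(C)C(C)(C)C)/C(C(=O)OC)=C/CCC(C(=O)OC)P(=O)(Oc1ccccc1)Oc1ccccc1
F12 | step 14 | methyl (2Z)-2-[(1R,3E,5E)-1-[(tert-butyldimethylsilyl)oxy]-7-[(4R)-2,2-dimethyl-1,3-dioxolan-4-yl]-6-methyl-3-(propan-2-yl)hepta-3,5-dien-1-yl]-5-hydroxypent-2-enoate | CC1(C)OC[C@H](O1)C/C(C)=C/C=C(/C(C)C)C[C@@H](O[Si](C)(C)C(C)(C)C)/C(C(=O)OC)=C/CCO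
F13 | step 14 | trifluoromethanesulfonate of F12 | CC1(C)OC[C@H](O1)C/C(C)=C/C=C(/C(C)C)C[C@@H](O[Si](C)(C)C(C)(C)C)/C(C(=O)OC)=C/CCOS(=O)(=O)C(F)(F)F
F14 | step 17 | C2 alcohol C3 acetate (25 without its triethylsilyl group) | OC[C@H](OC(C)=O)C/C(C)=C/C=C(/C(C)C)C[C@@H](O[Si](C)(C)C(C)(C)C)/C(C(=O)OC)=C/CCC(C(=O)OC)P(=O)(OCC(F)(F)F)OCC(F)(F)F
A1 | alternative 1 | C10 triethylsilyl ether of 28 | COC(=O)/C1=C\[C@H](OC(C)=O)C/C(C)=C/C=C(/C(C)C)C[C@@H](O[Si](CC)(CC)CC)/C(C(=O)OC)=C/CC1
A2 | alternative 1 | open-chain N-acyloxyphthalimide (C4 carboxyl) with C5 dienyl iodide | O=C(ON1C(=O)c2ccccc2C1=O)C[C@@H](OC(C)=O)/C=C(\C(=O)OC)CC/C=C(\C(=O)OC)[C@H](O[Si](CC)(CC)CC)C/C(C(C)C)=C\C=C(C)\I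
A3 | alternative 2 | 14-membered C7 ketone with 2-chloropropan-2-yl at C8 and tert-butyldiphenylsilyl ether at C10 | COC(=O)/C1=C\[C@H](OC(C)=O)C/C(C)=C/C(=O)[C@@H](C(C)(C)Cl)C[C@@H](O[Si](c2ccccc2)(c2ccccc2)C(C)(C)C)/C(C(=O)OC)=C/CC1
A4 | alternative 2 | open-chain C7 acid chloride with terminal isopropylidene | ClC(=O)/C=C(\C)C[C@@H](OC(C)=O)/C=C(\C(=O)OC)CC/C=C(\C(=O)OC)[C@H](O[Si](c1ccccc1)(c1ccccc1)C(C)(C)C)CC=C(C)C
A5 | alternative 3 | C10 tert-butyldimethylsilyl ether of 28 (identical with 27) | COC(=O)/C1=C\[C@H](OC(C)=O)C/C(C)=C/C=C(/C(C)C)C[C@@H](O[Si](C)(C)C(C)(C)C)/C(C(=O)OC)=C/CC1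
A6 | alternative 3 | cis-fused bicyclo[10.2.0] cyclobutene with methyl at C5 and isopropyl at C8 (one cis-fused diastereomer) | COC(=O)/C1=C\[C@H](OC(C)=O)C[C@]2(C)C=C[C@]2(C(C)C)C[C@@H](O[Si](C)(C)C(C)(C)C)/C(C(=O)OC)=C/CC1
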